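**Retrosynthetic overview**

1. Target ⇐ late acylations (C6 angelate, C2 and C10 acetates), a C4–OH-directed reduction of a C2 ketone and a C10–OH-directed 8,9-epoxidation ⇐ trans-fused hydroazulenone (4β,10α-dihydroxy-dauc-8-en-2-one, C6–OTBS).
2. Hydroazulenone ⇐ one-flask directed epoxidation/semipinacol shift of a cis-bicyclo[6.2.0]deca-2,4-diene-1,9-diol: the bond C2–C5, shared by the cyclobutane C2–C3–C4–C5 and the cyclooctadiene C2–C1–C10–C9–C8–C7–C6–C5, moves from C2 to C1 (4→5 ring expansion together with 8→7 ring contraction).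
3. Enabling feature: the tertiary cyclobutanol carbon C2 is a ring-fusion atom next to the C1(Me)=C10 double bond of the eight-membered ring, so the strained C2–C5 bond can lie antiperiplanar to the C1–O bond of the syn-epoxide while C2 becomes the ketone.
4. Bicyclo[6.2.0] diol ⇐ i-PrMgCl addition and dechlorination of the dichloroketene [2+2] adduct of the silyl trienol ether of a (7S)-7-silyloxy-2,5-dimethylcycloocta-2,4-dienone ⇐ Claisen ring expansion of a 2-ethylidene-6-vinyltetrahydropyran ⇐ (R)-3-silyloxyglutaric half-ester.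
5. Ring order: δ-lactone/tetrahydropyran (temporary) → cyclooctenone (temporary eight-membered ring) → cyclobutanone → cyclopentanone + cycloheptene (key step) → oxirane.

Key step: step 10

Assumption: 1 is bought as the (R)-half-ester (statin side-chain building block); it is also accessible from 3-(tert-butyldimethylsilyloxy)glutaric anhydride by alkaloid-mediated methanolysis.
Numbering: daucane numbering is used for all carbocycles (five-membered ring C1–C5; seven-membered ring C1, C10, C9, C8, C7, C6, C5; C1 carries the angular methyl, C4 the isopropyl group; β = face of the C1 methyl, α = face of H-5). In names of bicyclo[6.2.0]decanes the locants 1–10 correspond to daucane C2, C1, C10, C9, C8, C7, C6, C5, C4, C3.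

**Route**

Step 1
Reactants: 1 methyl hydrogen (3R)-3-[(tert-butyldimethylsilyl)oxy]pentanedioate; 2 N,O-dimethylhydroxylamine hydrochloride
Product: 3 (3S)-3-[(tert-butyldimethylsilyl)oxy]-5-[methoxy(methyl)amino]-5-oxopentanoic acid
Conditions: 2 (1.5 equiv), LiHMDS (4.2 equiv), THF, −78 → −20 °C; aq. citric acid
Reagents that add atoms: N,O-dimethylhydroxylamine hydrochloride, CNOC.Cl
Why: Aminolysis of the methyl ester by the lithium amide of MeNHOMe (Weinreb amide formation) should be chemoselective because the carboxylate formed first is inert; the silyloxy stereocentre (later C6) is not involved.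

Step 2
Reactants: 3 (3S)-3-[(tert-butyldimethylsilyl)oxy]-5-[methoxy(methyl)amino]-5-oxopentanoic acid; 4 methylmagnesium bromide
Product: 5 (3S)-3-[(tert-butyldimethylsilyl)oxy]-5-oxohexanoic acid
Conditions: MeMgBr (3 equiv), THF, 0 °C; aq. NaHSO4
Reagents that add atoms: methylmagnesium bromide, C[Mg]Br
Why: Weinreb ketone synthesis: the chelated tetrahedral adduct survives until work-up, so the Grignard reagent adds once, the carboxylate is spared and the β-silyloxy ketone is never exposed to base.

Step 3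
Reactants: 5 (3S)-3-[(tert-butyldimethylsilyl)oxy]-5-oxohexanoic acid; 6 vinylmagnesium bromide
Product: 8 (4S,6RS)-4-[(tert-butyldimethylsilyl)oxy]-6-ethenyl-6-methyloxan-2-one, via hydroxy acid 7 (not isolated)
Conditions: CH2=CHMgBr (3 equiv), CeCl3, THF, −78 → 0 °C; pH 4 work-up; then EDC·HCl, cat. DMAP, CH2Cl2, rt
Reagents that add atoms: vinylmagnesium bromide, C=C[Mg]Br
Why: Organocerium-moderated 1,2-addition of the vinyl Grignard reagent to the methyl ketone followed by carbodiimide (Steglich-type) lactonisation; the new carbinol centre (C8) forms as an epimer mixture that is of no consequence because C8 becomes sp2 in step 5.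

Step 4
Reactants: 8 (4S,6RS)-4-[(tert-butyldimethylsilyl)oxy]-6-ethenyl-6-methyloxan-2-one; 9 1,1-dibromoethane
Product: 10 (2Z,4R,6RS)-4-[(tert-butyldimethylsilyl)oxy]-6-ethenyl-2-ethylidene-6-methyloxane
Conditions: CH3CHBr2, Zn, TiCl4, TMEDA, cat. PbCl2, THF, 0 °C → rt; K2CO3 work-up
Reagents that add atoms: 1,1-dibromoethane, CC(Br)Br
Why: Takai–Utimoto alkylidenation (gem-dizinc/titanium reagent) should convert the lactone carbonyl into the Z-enol ether without touching the vinyl group or the silyl ether; the enol ether geometry only determines the C1 centre, which is flattened again in step 6.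

Step 5
Reactants: 10 (2Z,4R,6RS)-4-[(tert-butyldimethylsilyl)oxy]-6-ethenyl-2-ethylidene-6-methyloxane
Product: 11 (4Z,7S)-7-[(tert-butyldimethylsilyl)oxy]-2,5-dimethylcyclooct-4-en-1-one (C2 epimers)
Conditions: toluene, BHT, base-washed sealed tube, 185 °C
Reagents that add atoms: none
Why: Thermal Claisen ([3,3]) rearrangement of the 2-alkylidene-6-vinyltetrahydropyran forms C1–C10 and breaks O–C8, expanding the six-membered ether into the (Z)-cyclooct-4-enone (Claisen ring expansion); C6 is untouched and the C1 epimer mixture is irrelevant.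

Step 6
Reactants: 11 (4Z,7S)-7-[(tert-butyldimethylsilyl)oxy]-2,5-dimethylcyclooct-4-en-1-one
Product: 13 (2Z,4Z,7S)-7-[(tert-butyldimethylsilyl)oxy]-2,5-dimethylcycloocta-2,4-dien-1-one, via trimethylsilyl enol ether 12 (not isolated)
Conditions: TMSI, (Me3Si)2NH, CH2Cl2, −20 → 25 °C; then Pd(OAc)2 (1.05 equiv), MeCN, 25 °C
Reagents that add atoms: none
Why: Equilibrating silylation should give the more substituted (C1=C2) enol ether, and Saegusa–Ito oxidation (palladium enolate, β-hydride elimination toward the doubly activated C10–H) should then give the 2,4-dienone; no stereocentre is formed.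

Step 7
Reactants: 13 (2Z,4Z,7S)-7-[(tert-butyldimethylsilyl)oxy]-2,5-dimethylcycloocta-2,4-dien-1-one; 14 chlorotrimethylsilane; 15 dichloroacetyl chloride
Product: 17 (7S)-7-[(tert-butyldimethylsilyl)oxy]-10,10-dichloro-2,5-dimethyl-1-[(trimethylsilyl)oxy]bicyclo[6.2.0]deca-2,4-dien-9-one (cis-fused; 1-OSiMe3, H-8 and 7-OSi on the same face of the eight-membered ring), via silyl trienol ether 16 (not isolated)
Conditions: LDA, TMSCl (in situ), THF, −78 °C; solvent switch to hexane; then Cl2CHCOCl, Et3N, hexane, 0 → 25 °C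
Reagents that add atoms: chlorotrimethylsilane, C[Si](C)(C)Cl; dichloroacetyl chloride, O=C(Cl)C(Cl)Cl
Why: Kinetic α′-deprotonation with in situ silylation gives the cross-conjugated trienol ether, and thermal ketene–alkene [2+2] cycloaddition of dichloroketene should occur at its enol ether double bond with the carbonyl carbon bonding to C5 and CCl2 to C2; the suprafacial addition fixes the cis ring fusion, and approach anti to the allylic C6–OTBS group should set C5 and C2 relative to C6.

Step 8
Reactants: 17 (7S)-7-[(tert-butyldimethylsilyl)oxy]-10,10-dichloro-2,5-dimethyl-1-[(trimethylsilyl)oxy]bicyclo[6.2.0]deca-2,4-dien-9-one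
Product: 18 (7S)-7-[(tert-butyldimethylsilyl)oxy]-2,5-dimethyl-1-[(trimethylsilyl)oxy]bicyclo[6.2.0]deca-2,4-dien-9-one (cis-fused, same relative configuration as 17)
Conditions: Zn–Cu, NH4Cl, MeOH, 0 → 25 °C
Reagents that add atoms: none
Why: Zinc reduction of the α,α-dichloroketone (zinc enolates protonated by buffered methanol) should remove both chlorines under near-neutral conditions that keep the tertiary TMS ether, whose loss would open the β-oxy cyclobutanone by retro-aldol cleavage.

Step 9
Reactants: 18 (7S)-7-[(tert-butyldimethylsilyl)oxy]-2,5-dimethyl-1-[(trimethylsilyl)oxy]bicyclo[6.2.0]deca-2,4-dien-9-one; 19 isopropylmagnesium chloride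
Product: 21 (7S)-7-[(tert-butyldimethylsilyl)oxy]-2,5-dimethyl-9-(propan-2-yl)bicyclo[6.2.0]deca-2,4-diene-1,9-diol (cis-fused; 1-OH, H-8 and 7-OSi on one face; isopropyl cis to H-8, 9-OH trans to 1-OH), via trimethylsilyl ether 20 (not isolated)
Conditions: i-PrMgCl, CeCl3, THF, −78 °C; aq. NH4Cl; then K2CO3, MeOH, 0 °C → rt
Reagents that add atoms: isopropylmagnesium chloride, CC(C)[Mg]Cl
Why: The organocerium reagent should add to the strained, weakly enolisable cyclobutanone from the convex face of the cis-bicyclo[6.2.0] skeleton (anti to the C6 branch on the adjacent C5), which sets C4 with isopropyl cis to H-5; carbonate-mediated methanolysis then cleaves only the trimethylsilyl ether.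

Step 10
Reactants: 21 (7S)-7-[(tert-butyldimethylsilyl)oxy]-2,5-dimethyl-9-(propan-2-yl)bicyclo[6.2.0]deca-2,4-diene-1,9-diol; 22 tert-butyl hydroperoxide
Product: 24 6α-[(tert-butyldimethylsilyl)oxy]-4β,10α-dihydroxydauc-8-en-2-one (trans-fused hydroazulenone, 1β-methyl, 5α-H), via epoxy diol 23 (not isolated)
Conditions: VO(acac)2 (5 mol %), t-BuOOH (1.05 equiv), CH2Cl2, 0 °C; then Me2AlCl (3.5 equiv), −78 → −40 °C; Rochelle salt
Reagents that add atoms: tert-butyl hydroperoxide, CC(C)(C)OO
Why: Vanadium-catalysed, hydroxyl-directed epoxidation should deliver oxygen to C1=C10 on the face of the tertiary C2–OH (syn-epoxy alcohol 23; the allylic double bond reacts before the remote C8=C9 bond), and Me2AlCl then turns the hydroxyls into aluminium alkoxides, the C2–O–Al unit chelating the cis oxirane oxygen so that the C1–O bond is activated from inside the molecule. The C2–C5 σ-bond, common to the four- and eight-membered rings and antiperiplanar to C1–O, migrates to C1 with inversion while C2 becomes the carbonyl carbon, i.e. a semipinacol rearrangement of a 2,3-epoxy alcohol to a β-hydroxy ketone, whose closest precedent is the Lewis-acid ring expansion of 1-(oxiranyl)cyclobutanols to 2-(hydroxyalkyl)cyclopentanones. Ring modes: the cyclopentanone C1–C5 arises by one-carbon ring expansion of the cyclobutanol through the 1,2-shift (C1 is inserted between C2 and C5), and the cycloheptene (C1, C10, C9, C8, C7, C6, C5) is what remains of the cyclooctadiene once C2 has left it (transannular ring contraction), so no ring is closed by an external bond formation. Stereocontrol: C10 keeps the oxirane oxygen (α, set by the directed epoxidation), C1 is set by the stereospecific backside displacement (methyl trans to the C10–O bond), and retention at the migrating C5 gives the trans ring fusion. Selectivity needed: migration of C5 rather than C3 and cleavage of C1–O rather than of the allylic C10–O bond; the first should follow from the higher migratory aptitude of the secondary ring-fusion carbon and from the ring torsion that the directed epoxidation itself requires (O–C2–C1=C10 about 50°, which puts C5 anti and C3 gauche to the new C–O bond), the second from chelate activation at the tertiary carbon and the release of cyclobutane strain.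

Step 11
Reactants: 24 6α-[(tert-butyldimethylsilyl)oxy]-4β,10α-dihydroxydauc-8-en-2-one; 22 tert-butyl hydroperoxide
Product: 25 6α-[(tert-butyldimethylsilyl)oxy]-8α,9α-epoxy-4β,10α-dihydroxydaucan-2-one
Conditions: VO(acac)2 (5 mol %), t-BuOOH, CH2Cl2, 0 °C → rt
Reagents that add atoms: tert-butyl hydroperoxide, CC(C)(C)OO
Why: Vanadium-catalysed hydroxyl-directed epoxidation of the cyclic allylic alcohol should deliver oxygen to C8=C9 from the face of the C10–OH (syn, α), which sets C8 and C9; the ketone and the non-allylic tertiary alcohol do not interfere.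

Step 12
Reactants: 25 6α-[(tert-butyldimethylsilyl)oxy]-8α,9α-epoxy-4β,10α-dihydroxydaucan-2-one; 26 acetic anhydride
Product: 27 10α-acetoxy-6α-[(tert-butyldimethylsilyl)oxy]-8α,9α-epoxy-4β-hydroxydaucan-2-one
Conditions: Ac2O, pyridine, cat. DMAP, CH2Cl2, 0 °C → rt
Reagents that add atoms: acetic anhydride, CC(=O)OC(C)=O
Why: DMAP-catalysed acetylation should acylate the secondary C10 hydroxyl while the tertiary C4 hydroxyl stays free; masking C10–OH also keeps it from directing the next reduction to the wrong face.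

Step 13
Reactants: 27 10α-acetoxy-6α-[(tert-butyldimethylsilyl)oxy]-8α,9α-epoxy-4β-hydroxydaucan-2-one
Product: 28 10α-acetoxy-6α-[(tert-butyldimethylsilyl)oxy]-8α,9α-epoxydaucane-2α,4β-diol
Conditions: Me4NBH(OAc)3, MeCN/AcOH, −35 °C
Reagents that add atoms: none
Why: Evans–Saksena reduction: the triacetoxyborohydride should exchange an acetate for the C4–OH and deliver hydride intramolecularly to the β-face of the C2 ketone, giving the 2α-alcohol (1,3-trans to C4–OH) against the steric bias of the angular methyl.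

Step 14
Reactants: 28 10α-acetoxy-6α-[(tert-butyldimethylsilyl)oxy]-8α,9α-epoxydaucane-2α,4β-diol; 26 acetic anhydride
Product: 29 2α,10α-diacetoxy-6α-[(tert-butyldimethylsilyl)oxy]-8α,9α-epoxydaucan-4β-ol
Conditions: Ac2O, Et3N, DMAP, CH2Cl2, rt
Reagents that add atoms: acetic anhydride, CC(=O)OC(C)=O
Why: DMAP-catalysed acetylation of the remaining secondary (C2) hydroxyl; the hindered tertiary C4–OH should not react at room temperature.

Step 15
Reactants: 29 2α,10α-diacetoxy-6α-[(tert-butyldimethylsilyl)oxy]-8α,9α-epoxydaucan-4β-ol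
Product: 30 2α,10α-diacetoxy-8α,9α-epoxydaucane-4β,6α-diol
Conditions: TBAF, AcOH, THF, 0 °C → rt
Reagents that add atoms: none
Why: Fluoride-induced cleavage of the TBS ether, buffered with acetic acid so that the acetates should neither migrate nor hydrolyse and the oxirane is not opened.

Step 16
Reactants: 30 2α,10α-diacetoxy-8α,9α-epoxydaucane-4β,6α-diol; 31 angelic acid [(Z)-2-methylbut-2-enoic acid]
Product: 32 2α,10α-diacetoxy-6α-angeloyloxy-8α,9α-epoxydaucan-4β-ol, (1R,2S,4R,5S,6S,8R,9S,10S) (CNP0170993.1)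
Conditions: angelic acid, 2,4,6-trichlorobenzoyl chloride, Et3N, toluene, rt; then 30, 75 °C (no DMAP)
Reagents that add atoms: angelic acid, C/C=C(/C)C(=O)O
Why: Yamaguchi-type esterification through the mixed 2,4,6-trichlorobenzoic anhydride, run without a nucleophilic catalyst, should acylate only the secondary C6–OH and is the established way to make angelates without Z→E isomerisation to the tiglate.

**Compound list**

1 | methyl hydrogen (3R)-3-[(tert-butyldimethylsilyl)oxy]pentanedioate | CC(C)(C)[Si](C)(C)O[C@H](CC(=O)O)CC(=O)OC | starting material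
2 | N,O-dimethylhydroxylamine hydrochloride | CNOC.Cl | starting material
3 | (3S)-3-[(tert-butyldimethylsilyl)oxy]-5-[methoxy(methyl)amino]-5-oxopentanoic acid | CC(C)(C)[Si](C)(C)O[C@H](CC(=O)O)CC(=O)N(C)OC | intermediate
4 | methylmagnesium bromide | C[Mg]Br | starting material
5 | (3S)-3-[(tert-butyldimethylsilyl)oxy]-5-oxohexanoic acid | CC(C)(C)[Si](C)(C)O[C@H](CC(=O)O)CC(C)=O | intermediate
6 | vinylmagnesium bromide | C=C[Mg]Br | starting material
7 | (3S,5RS)-3-[(tert-butyldimethylsilyl)oxy]-5-hydroxy-5-methylhept-6-enoic acid | CC(C)(C)[Si](C)(C)O[C@H](CC(=O)O)CC(C)(O)C=C | intermediate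
8 | (4S,6RS)-4-[(tert-butyldimethylsilyl)oxy]-6-ethenyl-6-methyloxan-2-one | CC(C)(C)[Si](C)(C)O[C@H]1CC(C)(C=C)OC(=O)C1 | intermediate
9 | 1,1-dibromoethane | CC(Br)Br | starting material
10 | (2Z,4R,6RS)-4-[(tert-butyldimethylsilyl)oxy]-6-ethenyl-2-ethylidene-6-methyloxane | CC(C)(C)[Si](C)(C)O[C@H]1CC(C)(C=C)O/C(=C\C)C1 | intermediate
11 | (4Z,7S)-7-[(tert-butyldimethylsilyl)oxy]-2,5-dimethylcyclooct-4-en-1-one (C2 epimers) | CC(C)(C)[Si](C)(C)O[C@H]1C/C(C)=C\CC(C)C(=O)C1 | intermediate
12 | (7S)-7-[(tert-butyldimethylsilyl)oxy]-2,5-dimethyl-1-[(trimethylsilyl)oxy]cycloocta-1,4-diene (ring double bonds cis) | CC(C)(C)[Si](C)(C)O[C@H]1C/C(C)=C\C/C(C)=C(/O[Si](C)(C)C)C1 | intermediate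
13 | (2Z,4Z,7S)-7-[(tert-butyldimethylsilyl)oxy]-2,5-dimethylcycloocta-2,4-dien-1-one | CC(C)(C)[Si](C)(C)O[C@H]1C/C(C)=C\C=C(\C)C(=O)C1 | intermediate
14 | chlorotrimethylsilane | C[Si](C)(C)Cl | starting material
15 | dichloroacetyl chloride | O=C(Cl)C(Cl)Cl | starting material
16 | (8S)-8-[(tert-butyldimethylsilyl)oxy]-3,6-dimethyl-2-[(trimethylsilyl)oxy]cycloocta-1,3,5-triene (all ring double bonds cis) | C1/C(C)=C\C=C(\C)/C(O[Si](C)(C)C)=C\[C@H]1O[Si](C)(C)C(C)(C)C | intermediate
17 | (7S)-7-[(tert-butyldimethylsilyl)oxy]-10,10-dichloro-2,5-dimethyl-1-[(trimethylsilyl)oxy]bicyclo[6.2.0]deca-2,4-dien-9-one (cis-fused; 1-OSiMe3, H-8 and 7-OSi cofacial) | CC(C)(C)[Si](C)(C)O[C@H]1C/C(C)=C\C=C(\C)[C@]2(O[Si](C)(C)C)C(Cl)(Cl)C(=O)[C@H]12 | intermediate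
18 | (7S)-7-[(tert-butyldimethylsilyl)oxy]-2,5-dimethyl-1-[(trimethylsilyl)oxy]bicyclo[6.2.0]deca-2,4-dien-9-one (cis-fused, as 17) | CC(C)(C)[Si](C)(C)O[C@H]1C/C(C)=C\C=C(\C)[C@]2(O[Si](C)(C)C)CC(=O)[C@H]12 | intermediate
19 | isopropylmagnesium chloride | CC(C)[Mg]Cl | starting material
20 | (7S)-7-[(tert-butyldimethylsilyl)oxy]-2,5-dimethyl-9-(propan-2-yl)-1-[(trimethylsilyl)oxy]bicyclo[6.2.0]deca-2,4-dien-9-ol (cis-fused; isopropyl cis to H-8) | CC(C)(C)[Si](C)(C)O[C@H]1C/C(C)=C\C=C(\C)[C@]2(O[Si](C)(C)C)C[C@@](O)(C(C)C)[C@H]12 | intermediate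
21 | (7S)-7-[(tert-butyldimethylsilyl)oxy]-2,5-dimethyl-9-(propan-2-yl)bicyclo[6.2.0]deca-2,4-diene-1,9-diol (cis-fused; 1-OH, H-8, 7-OSi cofacial; 9-OH trans to 1-OH) | CC(C)(C)[Si](C)(C)O[C@H]1C/C(C)=C\C=C(\C)[C@]2(O)C[C@@](O)(C(C)C)[C@H]12 | intermediate
22 | tert-butyl hydroperoxide | CC(C)(C)OO | starting material
23 | 2,3-epoxide of 21, oxirane oxygen cis to the 1-OH: (7S)-7-[(tert-butyldimethylsilyl)oxy]-2,3-epoxy-2,5-dimethyl-9-(propan-2-yl)bicyclo[6.2.0]dec-4-ene-1,9-diol | CC(C)(C)[Si](C)(C)O[C@H]1C/C(C)=C\[C@H]2O[C@@]2(C)[C@]2(O)C[C@@](O)(C(C)C)[C@H]12 | intermediate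
24 | 6α-[(tert-butyldimethylsilyl)oxy]-4β,10α-dihydroxydauc-8-en-2-one | CC(C)(C)[Si](C)(C)O[C@H]1C/C(C)=C\[C@@H](O)[C@@]2(C)C(=O)C[C@@](O)(C(C)C)[C@H]12 | intermediate
25 | 6α-[(tert-butyldimethylsilyl)oxy]-8α,9α-epoxy-4β,10α-dihydroxydaucan-2-one | CC(C)(C)[Si](C)(C)O[C@H]1C[C@@]2(C)O[C@H]2[C@@H](O)[C@@]2(C)C(=O)C[C@@](O)(C(C)C)[C@H]12 | intermediate
26 | acetic anhydride | CC(=O)OC(C)=O | starting material
27 | 10α-acetoxy-6α-[(tert-butyldimethylsilyl)oxy]-8α,9α-epoxy-4β-hydroxydaucan-2-one | CC(C)(C)[Si](C)(C)O[C@H]1C[C@@]2(C)O[C@H]2[C@@H](OC(C)=O)[C@@]2(C)C(=O)C[C@@](O)(C(C)C)[C@H]12 | intermediate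
28 | 10α-acetoxy-6α-[(tert-butyldimethylsilyl)oxy]-8α,9α-epoxydaucane-2α,4β-diol | CC(C)(C)[Si](C)(C)O[C@H]1C[C@@]2(C)O[C@H]2[C@@H](OC(C)=O)[C@@]2(C)[C@@H](O)C[C@@](O)(C(C)C)[C@H]12 | intermediate
29 | 2α,10α-diacetoxy-6α-[(tert-butyldimethylsilyl)oxy]-8α,9α-epoxydaucan-4β-ol | CC(C)(C)[Si](C)(C)O[C@H]1C[C@@]2(C)O[C@H]2[C@@H](OC(C)=O)[C@@]2(C)[C@@H](OC(C)=O)C[C@@](O)(C(C)C)[C@H]12 | intermediate
30 | 2α,10α-diacetoxy-8α,9α-epoxydaucane-4β,6α-diol | O[C@H]1C[C@@]2(C)O[C@H]2[C@@H](OC(C)=O)[C@@]2(C)[C@@H](OC(C)=O)C[C@@](O)(C(C)C)[C@H]12 | intermediate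
31 | angelic acid, (Z)-2-methylbut-2-enoic acid | C/C=C(/C)C(=O)O | starting material
32 | 2α,10α-diacetoxy-6α-angeloyloxy-8α,9α-epoxydaucan-4β-ol, (1R,2S,4R,5S,6S,8R,9S,10S) | C/C=C(/C)C(=O)O[C@H]1C[C@@]2(C)O[C@H]2[C@@H](OC(C)=O)[C@@]2(C)[C@@H](OC(C)=O)C[C@@](O)(C(C)C)[C@H]12 | target

**Step count and risks**

Total step count: 16. Longest linear sequence: 16 steps (fully linear from 1).

Steps most likely to fail:

1. Step 10 (key step). What may go wrong: heterolysis of the allylic C10–O bond of the vinyl epoxide, or migration of C3 instead of C5, competes with the wanted 1,2-shift. Fallback, setting out from 21 and coming back at 25: epoxide 23 is made as in step 10 but isolated by filtration through triethylamine-deactivated silica. A second vanadium-catalysed epoxidation (VO(acac)2, excess t-BuOOH, benzene, 40 °C), now directed by the same tertiary hydroxyl in a bishomoallylic relationship to C8=C9, should give the syn,syn-bis-epoxide F1, in which C10 is no longer allylic. F1 is then rearranged with Me2AlCl (CH2Cl2, −78 °C) by the same semipinacol shift and should give 25 directly, so that step 11 is not needed.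

2. Step 7. What may go wrong: loss of the trimethylsilyl group from the 3-siloxycyclobutanone during cycloaddition, purification or dechlorination, followed by retro-aldol opening of the four-membered ring. Fallback, setting out from 13 and coming back at 21: kinetic enolisation with LDA and trapping with TBSCl/DMPU gives the more robust tert-butyldimethylsilyl trienol ether F2. Dichloroketene cycloaddition (dichlorocyclobutanone F3), Zn–Cu dechlorination (cyclobutanone F4) and i-PrMgCl/CeCl3 addition (tertiary alcohol F5) follow as in the main route. Both silyl ethers are then removed with TBAF (THF, 50 °C) to give triol F6, and TBSCl/imidazole (DMF, 0 °C) silylates only the secondary C6 hydroxyl, which returns 21.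

3. Step 13. What may go wrong: the hindered tertiary C4–OH fails to exchange onto boron, so hydride is not delivered to the β-face and reduction is slow or occurs from the α-face anti to the angular methyl; the acidic medium may also open the oxirane. Fallback, setting out from 27 and coming back at 29: Luche reduction (NaBH4, CeCl3·7H2O, MeOH, −40 °C, neutral medium) from the open α-face gives the 2β-alcohol F7. Mitsunobu reaction with acetic acid (PPh3, DIAD, toluene) then inverts C2 and installs the acetate in one operation, giving 29 directly, so that step 14 is not needed.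

Further compounds
F1 | step 10 | (7S)-7-[(tert-butyldimethylsilyl)oxy]-2,3:4,5-diepoxy-2,5-dimethyl-9-(propan-2-yl)bicyclo[6.2.0]decane-1,9-diol, both oxiranes on the face of the 1-OH | CC(C)(C)[Si](C)(C)O[C@H]1C[C@@]2(C)O[C@H]2[C@H]2O[C@@]2(C)[C@]2(O)C[C@@](O)(C(C)C)[C@H]12
F2 | step 7 | (8S)-2,8-bis[(tert-butyldimethylsilyl)oxy]-3,6-dimethylcycloocta-1,3,5-triene (all ring double bonds cis) | C1/C(C)=C\C=C(\C)/C(O[Si](C)(C)C(C)(C)C)=C\[C@H]1O[Si](C)(C)C(C)(C)C
F3 | step 7 | (7S)-1,7-bis[(tert-butyldimethylsilyl)oxy]-10,10-dichloro-2,5-dimethylbicyclo[6.2.0]deca-2,4-dien-9-one (cis-fused, as 17) | CC(C)(C)[Si](C)(C)O[C@H]1C/C(C)=C\C=C(\C)[C@]2(O[Si](C)(C)C(C)(C)C)C(Cl)(Cl)C(=O)[C@H]12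
F4 | step 7 | (7S)-1,7-bis[(tert-butyldimethylsilyl)oxy]-2,5-dimethylbicyclo[6.2.0]deca-2,4-dien-9-one (cis-fused, as 18) | CC(C)(C)[Si](C)(C)O[C@H]1C/C(C)=C\C=C(\C)[C@]2(O[Si](C)(C)C(C)(C)C)CC(=O)[C@H]12
F5 | step 7 | (7S)-1,7-bis[(tert-butyldimethylsilyl)oxy]-2,5-dimethyl-9-(propan-2-yl)bicyclo[6.2.0]deca-2,4-dien-9-ol (cis-fused; isopropyl cis to H-8) | CC(C)(C)[Si](C)(C)O[C@H]1C/C(C)=C\C=C(\C)[C@]2(O[Si](C)(C)C(C)(C)C)C[C@@](O)(C(C)C)[C@H]12
F6 | step 7 | (7S)-2,5-dimethyl-9-(propan-2-yl)bicyclo[6.2.0]deca-2,4-diene-1,7,9-triol (cis-fused; 1-OH, H-8, 7-OH cofacial) | O[C@H]1C/C(C)=C\C=C(\C)[C@]2(O)C[C@@](O)(C(C)C)[C@H]12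
F7 | step 13 | 10α-acetoxy-6α-[(tert-butyldimethylsilyl)oxy]-8α,9α-epoxydaucane-2β,4β-diol | CC(C)(C)[Si](C)(C)O[C@H]1C[C@@]2(C)O[C@H]2[C@@H](OC(C)=O)[C@@]2(C)[C@H](O)C[C@@](O)(C(C)C)[C@H]12
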